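**Retrosynthetic overview**

1. Atom labels: cyclopentane C1–C2–C3–C4–C5, seven-membered ring C1–C5–C6–C7–C8–C9–C10, cyclopropane C6–C7–C11, benzylic C7′. The strategy rests on the seven-membered carbocycle that carries oxygen at C1, the quaternary C4 on C5 and the cis-fused gem-dimethylcyclopropane on C6–C7. With a carbonyl restored at C8 it is a cycloheptane-1,4-dione, that is, a cyclopentane-1,3-dione enlarged by the two sp2 carbons of 3,3-dimethylcyclopropene.
2. Target ⇒ double formylation of the arene; C7′–isobutyl by allylation of a benzylic cation inside the oxepine; O–C1 aryl ether by Pd C–O coupling; aryl on C7′ by Grignard addition to the C7′ aldehyde.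
3. Carbocyclic core ⇒ C8 deoxygenation; C10 methyl by alkoxide-directed conjugate addition to the C9=C10 enone; cyclopentane by Barbier closure of C2 onto C1.
4. Key disconnection: C5–C6 and C7–C8 by [2+2] photocycloaddition of the dione enol double bond C8=C5 (held as a cyclic enol ether with the C2 oxygen) to the cyclopropene, then retro-aldol cleavage of C5–C8. C4 comes from Pd-catalysed asymmetric allylation of cyclopentane-1,3-dione with isoprene monoepoxide.
5. Order of ring formation: cyclopentenone (given) → dihydropyran tether → cyclobutane on the cyclopropane → seven-membered ring (ring expansion) → cyclopentane → oxepine.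

Key step: step 8

Remark on the precursor: the enol of the 2-substituted cyclopentane-1,3-dione is not used free but as its internal six-membered enol ether with the C2 oxygen (compound 8). Only in this form does C4 sit in a ring fused to the reacting double bond, where it can bias the approach of the cyclopropene. The retro-aldol is then released by aqueous acid in the same operation, which also frees the C2 alcohol.

Assumption: the (S,S)-ligand in step 1 is taken to deliver (S)-3; if the sense of induction with this carbon nucleophile is opposite, the (R,R)-ligand is used.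

**Route**

Step 1
Reactants: 1 cyclopentane-1,3-dione; 2 2-methyl-2-vinyloxirane (racemic)
Product: 3 (S)-3-hydroxy-2-(1-hydroxy-2-methylbut-3-en-2-yl)cyclopent-2-en-1-one
Conditions: Pd2(dba)3·CHCl3 (1 mol %), (S,S)-N,N′-(cyclohexane-1,2-diyl)bis[2-(diphenylphosphino)-1-naphthamide] (3 mol %), CH2Cl2, 23 °C; work-up without acid
Reagents that add atoms: none
Why: Tsuji–Trost-type dynamic kinetic asymmetric allylic alkylation: the π-allyl complexes from racemic 2 interconvert, and the acidic dione, directed by the alkoxide, should attack through carbon at the more substituted terminus, so the chiral ligand sets the quaternary C4 as (S); acid is avoided so that the primary alcohol does not cyclodehydrate onto the enol.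

Step 2
Reactants: 3 (S)-3-hydroxy-2-(1-hydroxy-2-methylbut-3-en-2-yl)cyclopent-2-en-1-one
Product: 4 (S)-2-(1-hydroxy-2-methylbut-3-en-2-yl)-3-methoxycyclopent-2-en-1-one
Conditions: TMSCHN2, MeOH–toluene, 0 °C
Reagents that add atoms: trimethylsilyldiazomethane, C[Si](C)(C)C=[N+]=[N-]
Why: O-methylation of the vinylogous acid by a diazoalkane (as for a carboxylic acid) masks the acidic enol as a vinylogous ester; the neutral alcohol is untouched and both carbonyl positions are equivalent, so one product should form.

Step 3
Reactants: 4 (S)-2-(1-hydroxy-2-methylbut-3-en-2-yl)-3-methoxycyclopent-2-en-1-one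
Product: 5 (S)-2-[1-(tert-butyldiphenylsilyloxy)-2-methylbut-3-en-2-yl]-3-methoxycyclopent-2-en-1-one
Conditions: TBDPSCl, imidazole, DMF, 23 °C
Reagents that add atoms: tert-butyl(chloro)diphenylsilane, CC(C)(C)[Si](Cl)(c1ccccc1)c1ccccc1
Why: Standard silylation of the primary (neopentyl) alcohol; the bulky, acid-stable TBDPS group is chosen because it later shields one face of the enone.

Step 4
Reactants: 5 (S)-2-[1-(tert-butyldiphenylsilyloxy)-2-methylbut-3-en-2-yl]-3-methoxycyclopent-2-en-1-one
Product: 7 (S)-2-[1-(tert-butyldiphenylsilyloxy)-4-hydroxy-2-methylbutan-2-yl]-3-methoxycyclopent-2-en-1-one, via B-alkyl-9-BBN adduct 6 (not isolated)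
Conditions: 9-BBN, THF, 23 → 50 °C; then aq. NaOH, H2O2, 0 °C
Reagents that add atoms: hydrogen peroxide, OO
Why: Anti-Markovnikov hydroboration–oxidation of the monosubstituted alkene gives the C2 alcohol; the tetrasubstituted, electron-poor enone double bond and the vinylogous ester carbonyl should be inert to 9-BBN.

Step 5
Reactants: 7 (S)-2-[1-(tert-butyldiphenylsilyloxy)-4-hydroxy-2-methylbutan-2-yl]-3-methoxycyclopent-2-en-1-one
Product: 8 (S)-4-[(tert-butyldiphenylsilyloxy)methyl]-4-methyl-3,4,6,7-tetrahydrocyclopenta[b]pyran-5(2H)-one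
Conditions: PPTS (cat.), toluene, 4 Å MS, 80 °C
Reagents that add atoms: none
Why: Acid-catalysed intramolecular vinylogous transesterification (addition–elimination at the β-carbon with loss of methanol) closes the six-membered cyclic enol ether between the C2 oxygen and the enol carbon; only this ring can form because the C7′ oxygen is silylated.

Step 6
Reactants: 9 3-methylbut-2-enal
Product: 10 3-methylbut-2-enal p-toluenesulfonylhydrazone
Conditions: TsNHNH2, MeOH, 23 °C
Reagents that add atoms: p-toluenesulfonyl hydrazide, Cc1ccc(cc1)S(=O)(=O)NN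
Why: Condensation of the aldehyde with the sulfonyl hydrazide gives the hydrazone needed for carbene generation.

Step 7
Reactants: 10 3-methylbut-2-enal p-toluenesulfonylhydrazone
Product: 13 3,3-dimethylcyclopropene, via tosylhydrazone sodium salt 11 (not isolated), via 1-diazo-3-methylbut-2-ene 12 (not isolated)
Conditions: NaOMe, diglyme, 23 °C; then 160 °C, product distilled into a trap at −78 °C
Reagents that add atoms: none
Why: Bamford–Stevens reaction: the salt loses sulfinate to give the vinyl diazoalkane, which loses N2 to an alkenylcarbene that closes onto its own double bond to the cyclopropene; the volatile product should distil from the hot mixture as it forms.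

Step 8
Reactants: 8 (S)-4-[(tert-butyldiphenylsilyloxy)methyl]-4-methyl-3,4,6,7-tetrahydrocyclopenta[b]pyran-5(2H)-one; 13 3,3-dimethylcyclopropene
Product: 15 2-[(2S)-1-(tert-butyldiphenylsilyloxy)-4-hydroxy-2-methylbutan-2-yl]-8,8-dimethylbicyclo[5.1.0]octane-3,6-dione (ketones at C1 and C8; cis-fused cyclopropane on C6–C7; C5 side chain trans to CMe2), via alkoxycyclobutane photoadduct 14 (not isolated)
Conditions: 13 (8 equiv), hν (λ ≥ 300 nm, Pyrex), CH2Cl2, −40 °C; excess 13 purged; then 1 M aq. HCl, THF, 23 °C
Reagents that add atoms: water, O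
Why: Proposed new method: direct irradiation populates the enone triplet of 8, which adds to the strained π bond of 13 through a 1,4-biradical that collapses to the alkoxycyclobutane 14 (C5–C6 and C7–C8 formed; the four-membered ring closes by radical recombination, suprafacially on the cyclopropene, so the cyclopropane is cis-fused), a reaction of the de Mayo type known for enols and enol ethers of cyclic 1,3-diketones with ordinary alkenes but not with a cyclopropene. Aqueous acid then opens the donor–acceptor cyclobutane by retro-aldol cleavage of C5–C8, driven by the strain of the bicyclo[2.1.0]pentane, so the seven-membered ring arises by two-carbon ring expansion and not by cyclisation, and water converts the oxocarbenium ion into the C8 ketone and the free C2 alcohol. The step needs one combination of face and orientation: attack on the face of the C8=C5 bond anti to the pseudoaxial CH2OTBDPS group on C4, with the CMe2 bridge turned toward the cyclopentanone and away from the quaternary C4; the six-membered enol-ether tether, which holds C4 in a ring fused to the reacting double bond, and the size of the silyl ether are the elements meant to secure both, and this sets C6 and C7 relative to C4. C5 is set last, by protonation of the enol and equilibration under the same acid, which should place the bulky C4 substituent trans to the CMe2 bridge. Both components are symmetric about the reacting bonds, so no regiochemical question arises.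

Step 9
Reactants: 15 2-[(2S)-1-(tert-butyldiphenylsilyloxy)-4-hydroxy-2-methylbutan-2-yl]-8,8-dimethylbicyclo[5.1.0]octane-3,6-dione
Product: 16 2-[(2S)-1-(tert-butyldiphenylsilyloxy)-4-iodo-2-methylbutan-2-yl]-8,8-dimethylbicyclo[5.1.0]octane-3,6-dione (same configuration)
Conditions: I2, PPh3, imidazole, CH2Cl2, 0 → 23 °C
Reagents that add atoms: iodine, II
Why: Appel iodination of the primary alcohol; the ketones do not react, and any lactol form is drained through the open alcohol.

Step 10
Reactants: 16 2-[(2S)-1-(tert-butyldiphenylsilyloxy)-4-iodo-2-methylbutan-2-yl]-8,8-dimethylbicyclo[5.1.0]octane-3,6-dione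
Product: 17 tricyclic hydroxy ketone (cyclopentane C1–C2–C3–C4–C5 cis-fused to the seven-membered ring; C1–OH, C5–H and the C4 CH2OTBDPS group on one face of the cyclopentane; C8 ketone)
Conditions: SmI2 (2.5 equiv), NiI2 (2 mol %), THF, 0 °C
Reagents that add atoms: none
Why: Samarium Barbier cyclisation: Ni-catalysed reduction of the C–I bond should outpace ketyl formation at the cyclopropyl ketone, and the C2 organosamarium adds to the nearby C1 ketone in a five-membered closure; the three-atom tether on C5 can reach C1 only from its own face, which gives the cis ring fusion (C1–OH cis to C5–H), and a transannular hemiketal with C8, if it forms, is in equilibrium and harmless.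

Step 11
Reactants: 17 tricyclic hydroxy ketone
Product: 20 γ-hydroxy enone (C9=C10 double bond conjugated with the C8 ketone; C1–OH free), via bis(trimethylsilyl) derivative 18 (not isolated), via O-trimethylsilyl enone 19 (not isolated)
Conditions: LDA (2.2 equiv), TMSCl, THF, −78 °C; Pd(OAc)2 (1.1 equiv), MeCN, 23 °C; then 10% aq. citric acid, THF
Reagents that add atoms: none
Why: Saegusa–Ito dehydrogenation: kinetic deprotonation occurs at C9 (C7 is a cyclopropane methine), Pd(II) turns the C8 silyl enol ether into the C9=C10 enone by β-hydride elimination, and the mild acid removes the tertiary TMS ether.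

Step 12
Reactants: 20 γ-hydroxy enone
Product: 21 C10-methyl ketone (C10–CH3 cis to C1–OH; C8 ketone)
Conditions: MeMgCl (4 equiv), THF, −78 → 0 °C
Reagents that add atoms: methylmagnesium chloride, C[Mg]Cl
Why: Alkoxide-directed (ligand-assisted) conjugate addition: the magnesium alkoxide at C1 should deliver the methyl group to the adjacent β-carbon C10 on its own face, which sets the C10 methyl cis to the C1 oxygen.

Step 13
Reactants: 21 C10-methyl ketone
Product: 22 diol (C8 now CH2; tertiary C1–OH and primary C7′–OH)
Conditions: N2H4·H2O, KOH, diethylene glycol, 130 → 195 °C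
Reagents that add atoms: none
Why: Wolff–Kishner reduction (Huang-Minlon modification) removes the C8 carbonyl through an anionic pathway with no radical or cation at the cyclopropylcarbinyl position, so the cyclopropane should survive; the hot KOH also cleaves the primary TBDPS ether.

Step 14
Reactants: 22 diol
Product: 23 C7′ aldehyde (C1–OH free)
Conditions: Dess–Martin periodinane, CH2Cl2, 23 °C
Reagents that add atoms: none
Why: Dess–Martin oxidation of the primary alcohol; the tertiary alcohol cannot be oxidised and the aldehyde has no α-hydrogen.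

Step 15
Reactants: 24 1,3-bis(benzyloxy)-5-bromobenzene
Product: 25 1,5-bis(benzyloxy)-3-bromo-2-iodobenzene
Conditions: NIS, MeCN, 23 °C
Reagents that add atoms: N-iodosuccinimide, O=C1CCC(=O)N1I
Why: Electrophilic aromatic iodination at the position ortho to one benzyloxy group and para to the other, which is less hindered than the position between the two ethers.

Step 16
Reactants: 25 1,5-bis(benzyloxy)-3-bromo-2-iodobenzene; 23 C7′ aldehyde
Product: 27 C7′ benzylic alcohol (aryl = 2,4-bis(benzyloxy)-6-bromophenyl; C7′ epimers), via aryl Grignard reagent 26 (not isolated)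
Conditions: 25 (2.3 equiv), i-PrMgCl·LiCl, THF, −40 °C; then 23, −40 → 0 °C; aq. NH4Cl
Reagents that add atoms: none
Why: Iodine–magnesium exchange is selective for the C–I bond and gives an ortho-bromoaryl Grignard reagent that is stable below 0 °C; one equivalent is consumed by the C1–OH and the second adds 1,2 to the aldehyde, and the C7′ configuration is irrelevant because C7′ is oxidised next.

Step 17
Reactants: 27 C7′ benzylic alcohol
Product: 28 aryl ketone (C7′=O; C1–OH free; aryl bromide)
Conditions: Dess–Martin periodinane, CH2Cl2, 23 °C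
Reagents that add atoms: none
Why: Dess–Martin oxidation removes the secondary benzylic hydroxyl, which the aryl–palladium intermediate of the next step could otherwise oxidise; the ketone has no α-hydrogen.

Step 18
Reactants: 28 aryl ketone
Product: 29 oxepinone (aryl ether O–C1 closed; C7′=O; two benzyl ethers)
Conditions: Pd(OAc)2 (5 mol %), rac-2-(di-tert-butylphosphino)-1,1′-binaphthyl (6 mol %), Cs2CO3, toluene, 80 °C
Reagents that add atoms: none
Why: Buchwald–Hartwig-type intramolecular C–O coupling of the tertiary alkoxide with the aryl bromide closes the seven-membered oxepine; the C1 oxygen and C7′ lie on the same face of the cyclopentane so only the cis bridge can form, and a tertiary alkoxide cannot undergo β-hydride elimination.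

Step 19
Reactants: 29 oxepinone
Product: 30 oxepinol (C7′–OH; configuration at C7′ not relevant)
Conditions: LiAlH4, THF, 0 °C
Reagents that add atoms: none
Why: Hydride reduction of the hindered aryl ketone gives the benzylic alcohol, whose configuration does not matter because it is ionised in the next step.

Step 20
Reactants: 30 oxepinol
Product: 31 C7′-(2-methylallyl) bis(benzyl ether) (new chain on the face of C7′ syn to the C4 methyl)
Conditions: trimethyl(2-methylallyl)silane, BF3·OEt2, CH2Cl2, −78 → −40 °C
Reagents that add atoms: trimethyl(2-methylallyl)silane, CC(=C)C[Si](C)(C)C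
Why: Lewis acid ionisation gives a benzylic cation stabilised by three ortho/para oxygen substituents, which the allylsilane traps (Hosomi–Sakurai-type SN1 allylation); attack should occur on the face of C7′ opposite to the C2–C3 bridge of the bicyclo[4.2.1] framework, which sets C7′, and the quaternary C4 rules out elimination.

Step 21
Reactants: 31 C7′-(2-methylallyl) bis(benzyl ether)
Product: 32 C7′-isobutyl diphenol (both phenols free; arene positions between the oxygens unsubstituted)
Conditions: H2 (1 atm), Pd/C, EtOAc, 23 °C
Reagents that add atoms: none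
Why: Heterogeneous hydrogenation saturates the 1,1-disubstituted alkene to the isobutyl group and cleaves both benzyl ethers; the unactivated cyclopropane and the tertiary-alkyl aryl ether should not be hydrogenolysed.

Step 22
Reactants: 32 C7′-isobutyl diphenol
Product: 34 CNP0189833.2 (target), via bis(iminium) salt 33 (not isolated)
Conditions: POCl3, DMF, MeCN, 0 → 23 °C; then H2O, 50 °C
Reagents that add atoms: N,N-dimethylformamide, CN(C)C=O; water, O
Why: Vilsmeier–Haack formylation of the phloroglucinol-type ring at its two free positions (each ortho/para to oxygen), as in the preparation of diformylphloroglucinol; hydrolysis of the bis(iminium) salt gives the dialdehyde.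

**Compound list**

1 | cyclopentane-1,3-dione | O=C1CCC(=O)C1 | starting material
2 | 2-methyl-2-vinyloxirane (racemic) | C=CC1(C)CO1 | starting material
3 | (S)-3-hydroxy-2-(1-hydroxy-2-methylbut-3-en-2-yl)cyclopent-2-en-1-one | C=C[C@@](CO)(C)C1=C(O)CCC1=O | intermediate
4 | (S)-2-(1-hydroxy-2-methylbut-3-en-2-yl)-3-methoxycyclopent-2-en-1-one | C=C[C@@](CO)(C)C1=C(OC)CCC1=O | intermediate
5 | (S)-2-[1-(tert-butyldiphenylsilyloxy)-2-methylbut-3-en-2-yl]-3-methoxycyclopent-2-en-1-one | C=C[C@@](CO[Si](c1ccccc1)(c1ccccc1)C(C)(C)C)(C)C1=C(OC)CCC1=O | intermediate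
6 | B-alkyl-9-borabicyclo[3.3.1]nonane adduct of 5 (boron on the terminal carbon C2) | B1(CC[C@@](CO[Si](c2ccccc2)(c2ccccc2)C(C)(C)C)(C)C2=C(OC)CCC2=O)C2CCCC1CCC2 | intermediate
7 | (S)-2-[1-(tert-butyldiphenylsilyloxy)-4-hydroxy-2-methylbutan-2-yl]-3-methoxycyclopent-2-en-1-one | OCC[C@@](CO[Si](c1ccccc1)(c1ccccc1)C(C)(C)C)(C)C1=C(OC)CCC1=O | intermediate
8 | (S)-4-[(tert-butyldiphenylsilyloxy)methyl]-4-methyl-3,4,6,7-tetrahydrocyclopenta[b]pyran-5(2H)-one (key-step precursor; cyclic enol ether of the 2-substituted dione) | C1C[C@@](CO[Si](c2ccccc2)(c2ccccc2)C(C)(C)C)(C)C2=C(O1)CCC2=O | intermediate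
9 | 3-methylbut-2-enal | CC(C)=CC=O | starting material
10 | 3-methylbut-2-enal p-toluenesulfonylhydrazone | CC(C)=C/C=N/NS(=O)(=O)c1ccc(C)cc1 | intermediate
11 | sodium salt of 10 | CC(C)=C/C=N/[N-]S(=O)(=O)c1ccc(C)cc1.[Na+] | intermediate
12 | 1-diazo-3-methylbut-2-ene | CC(C)=CC=[N+]=[N-] | intermediate
13 | 3,3-dimethylcyclopropene | CC1(C)C=C1 | intermediate
14 | alkoxycyclobutane photoadduct (cyclobutane C5–C6–C7–C8 fused to cyclopentanone, tetrahydropyran and gem-dimethylcyclopropane; new bonds anti to CH2OTBDPS; CMe2 syn to the cyclopentanone) | C1C[C@@](CO[Si](c2ccccc2)(c2ccccc2)C(C)(C)C)(C)[C@]23C(=O)CC[C@@]2(O1)[C@@H]1[C@H]3C1(C)C | intermediate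
15 | 2-[(2S)-1-(tert-butyldiphenylsilyloxy)-4-hydroxy-2-methylbutan-2-yl]-8,8-dimethylbicyclo[5.1.0]octane-3,6-dione (key-step product; ketones at C1 and C8; cis-fused; side chain trans to CMe2) | OCC[C@@](CO[Si](c1ccccc1)(c1ccccc1)C(C)(C)C)(C)[C@H]1[C@H]2[C@@H](C(=O)CCC1=O)C2(C)C | intermediate
16 | 2-[(2S)-1-(tert-butyldiphenylsilyloxy)-4-iodo-2-methylbutan-2-yl]-8,8-dimethylbicyclo[5.1.0]octane-3,6-dione (same configuration as 15) | ICC[C@@](CO[Si](c1ccccc1)(c1ccccc1)C(C)(C)C)(C)[C@H]1[C@H]2[C@@H](C(=O)CCC1=O)C2(C)C | intermediate
17 | tricyclic hydroxy ketone (cis-fused cyclopentanol; C1–OH cis to C5–H and to CH2OTBDPS on C4; C8 ketone) | O[C@]12CC[C@@](CO[Si](c3ccccc3)(c3ccccc3)C(C)(C)C)(C)[C@H]1[C@H]1[C@@H](C(=O)CC2)C1(C)C | intermediate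
18 | bis(trimethylsilyl) derivative of 17 (C1–OTMS; C8=C9 silyl enol ether) | C[Si](C)(C)O[C@]12CC[C@@](CO[Si](c3ccccc3)(c3ccccc3)C(C)(C)C)(C)[C@H]1[C@H]1[C@@H](C(O[Si](C)(C)C)=CC2)C1(C)C | intermediate
19 | O-trimethylsilyl enone (C1–OTMS; C9=C10; C8 ketone) | C[Si](C)(C)O[C@]12CC[C@@](CO[Si](c3ccccc3)(c3ccccc3)C(C)(C)C)(C)[C@H]1[C@H]1[C@@H](C(=O)C=C2)C1(C)C | intermediate
20 | γ-hydroxy enone (C1–OH; C9=C10; C8 ketone) | O[C@]12CC[C@@](CO[Si](c3ccccc3)(c3ccccc3)C(C)(C)C)(C)[C@H]1[C@H]1[C@@H](C(=O)C=C2)C1(C)C | intermediate
21 | C10-methyl ketone (C10–CH3 cis to C1–OH; C8 ketone) | O[C@]12CC[C@@](CO[Si](c3ccccc3)(c3ccccc3)C(C)(C)C)(C)[C@H]1[C@H]1[C@@H](C(=O)C[C@@H]2C)C1(C)C | intermediate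
22 | diol (C8 = CH2; tertiary C1–OH; primary C7′–OH) | O[C@]12CC[C@@](CO)(C)[C@H]1[C@H]1[C@@H](CC[C@@H]2C)C1(C)C | intermediate
23 | C7′ aldehyde (C1–OH free) | O[C@]12CC[C@@](C=O)(C)[C@H]1[C@H]1[C@@H](CC[C@@H]2C)C1(C)C | intermediate
24 | 1,3-bis(benzyloxy)-5-bromobenzene | Brc1cc(OCc2ccccc2)cc(OCc2ccccc2)c1 | starting material
25 | 1,5-bis(benzyloxy)-3-bromo-2-iodobenzene | Ic1c(Br)cc(OCc2ccccc2)cc1OCc1ccccc1 | intermediate
26 | [2,4-bis(benzyloxy)-6-bromophenyl]magnesium chloride (LiCl complex) | Cl[Mg]c1c(Br)cc(OCc2ccccc2)cc1OCc1ccccc1 | intermediate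
27 | C7′ benzylic alcohol (aryl = 2,4-bis(benzyloxy)-6-bromophenyl; C7′ epimers) | O[C@]12CC[C@@](C(O)c3c(Br)cc(OCc4ccccc4)cc3OCc3ccccc3)(C)[C@H]1[C@H]1[C@@H](CC[C@@H]2C)C1(C)C | intermediate
28 | aryl ketone (C7′=O; C1–OH; aryl bromide) | O[C@]12CC[C@@](C(=O)c3c(Br)cc(OCc4ccccc4)cc3OCc3ccccc3)(C)[C@H]1[C@H]1[C@@H](CC[C@@H]2C)C1(C)C | intermediate
29 | oxepinone (O–C1 aryl ether closed; C7′=O) | O=C1c2c(OCc3ccccc3)cc(OCc3ccccc3)cc2O[C@]23CC[C@@]1(C)[C@H]2[C@H]1[C@@H](CC[C@@H]3C)C1(C)C | intermediate
30 | oxepinol (C7′–OH; configuration at C7′ not relevant) | OC1c2c(OCc3ccccc3)cc(OCc3ccccc3)cc2O[C@]23CC[C@@]1(C)[C@H]2[C@H]1[C@@H](CC[C@@H]3C)C1(C)C | intermediate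
31 | C7′-(2-methylallyl) bis(benzyl ether) | C=C(C)C[C@H]1c2c(OCc3ccccc3)cc(OCc3ccccc3)cc2O[C@]23CC[C@@]1(C)[C@H]2[C@H]1[C@@H](CC[C@@H]3C)C1(C)C | intermediate
32 | C7′-isobutyl diphenol | CC(C)C[C@H]1c2c(O)cc(O)cc2O[C@]23CC[C@@]1(C)[C@H]2[C@H]1[C@@H](CC[C@@H]3C)C1(C)C | intermediate
33 | bis(N,N-dimethyliminium) dichloride of the target dialdehyde | CC(C)C[C@H]1c2c(O)c(C=[N+](C)C)c(O)c(C=[N+](C)C)c2O[C@]23CC[C@@]1(C)[C@H]2[C@H]1[C@@H](CC[C@@H]3C)C1(C)C.[Cl-].[Cl-] | intermediate
34 | CNP0189833.2 | CC(C)C[C@H]1c2c(O)c(C=O)c(O)c(C=O)c2O[C@]23CC[C@@]1(C)[C@H]2[C@H]1[C@@H](CC[C@@H]3C)C1(C)C | target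

**Step count**

Total: 22 steps. Longest linear sequence: 19 steps (1–5, 8–14, 16–22).

**Steps most likely to fail**

1. Step 8 (key step). The triplet enone may pass its energy to the cyclopropene (dimerisation of 13), or the biradical may revert instead of closing. The facial preference or the orientation of the CMe2 bridge may also be too weak to give one C6/C7 configuration relative to C4. Fallback with known reaction types: setting out from 8, irradiation in acetylene-saturated CH2Cl2 (λ ≥ 300 nm, −60 °C) should give the cyclobutene photoadduct F1 by enone–alkyne [2+2] photocycloaddition on the face anti to CH2OTBDPS. 1,3-Dipolar cycloaddition of 2-diazopropane (Et2O, −30 → 0 °C) to the strained cyclobutene, from the face flanked by the cyclopentanone and not by the quaternary C4, should give the 1-pyrazoline F2. Photolysis of F2 (350 nm, benzene) extrudes N2 and closes the cyclopropane, which gives 14; the acid treatment of step 8 then brings the route back at 15. Here the orientation of the CMe2 bridge is decided in a thermal, sterically governed cycloaddition and not in the excited state.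

2. Step 18. Reductive elimination of the hindered tertiary alkoxide to form the bridged seven-membered ring may be slow, so that protodebromination of the aryl bromide takes over. Fallback: setting out from 27 (steps 17 and 19 are then not needed), treatment with LiTMP (5 equiv, THF, −78 → 0 °C) should deprotonate the arene position between Br and OBn and expel LiBr to give an aryne. The tertiary C1 alkoxide adds to the aryne carbon next to C7′, the position favoured both by the neighbouring alkoxy group and by the tether, and protonation brings the route back at 30.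

3. Step 12. 1,2-Addition to the C8 ketone may compete, or the methyl group may be delivered to the face of C10 opposite to the C1 oxygen. Fallback: setting out from 20, silylation with (bromomethyl)chlorodimethylsilane (imidazole, CH2Cl2) should give the (bromomethyl)dimethylsilyl ether F3. Silicon-tethered radical cyclisation (Bu3SnH, AIBN, benzene, 80 °C) closes the five-membered ring onto C10 on the face of the C1 oxygen and gives the cyclic siloxane F4. Protodesilylation (TBAF, DMF, 70 °C) turns C10–CH2–Si into C10–CH3 and frees the C1–OH, which brings the route back at 21 with the methyl cis to the oxygen by construction.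

**Further compounds**

F1 | step 8 | cyclobutene photoadduct of 8 and acetylene (C6=C7) | C1C[C@@](CO[Si](c2ccccc2)(c2ccccc2)C(C)(C)C)(C)[C@]23C(=O)CC[C@@]2(O1)C=C3
F2 | step 8 | 1-pyrazoline from F1 and 2-diazopropane (CMe2 on C6, N on C7, syn to the cyclopentanone) | C1C[C@@](CO[Si](c2ccccc2)(c2ccccc2)C(C)(C)C)(C)[C@]23C(=O)CC[C@@]2(O1)[C@H]1N=NC(C)(C)[C@H]13
F3 | step 12 | (bromomethyl)dimethylsilyl ether of 20 | BrC[Si](C)(C)O[C@]12CC[C@@](CO[Si](c3ccccc3)(c3ccccc3)C(C)(C)C)(C)[C@H]1[C@H]1[C@@H](C(=O)C=C2)C1(C)C
F4 | step 12 | cyclic siloxane (C10–CH2–SiMe2–O–C1; C8 ketone) | O1[C@]23CC[C@@](CO[Si](c4ccccc4)(c4ccccc4)C(C)(C)C)(C)[C@H]2[C@H]2[C@@H](C(=O)C[C@@H]3C[Si]1(C)C)C2(C)C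
F0 | step 18 | none | none
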